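## Analysis of the target

The target (30) is a tridepside. It has three orsellinate-type benzene rings A, B and C, each with a carboxyl carbon at position 1, oxygen at positions 2 and 4 and a methyl group at position 6 (ring atoms are called A1–A6, B1–B6, C1–C6 in this sense). Ring A is joined through its carboxyl to the B4 oxygen, ring B through its carboxyl to the C4 oxygen, and ring C ends in a methyl ester. There is no stereocentre and no stereogenic double bond, so the problem is purely one of regiochemistry and chemoselectivity. All six ring oxygens differ in fate: A2–OH and B2–OH are free and hydrogen-bonded to their ester carbonyls, A4–O and C2–O are methyl ethers, and B4–O and C4–O are acylated. The two aryl ester bonds are the sensitive groups: as activated esters they can be cleaved or transposed by phenoxides, alkoxides and amines, and they are liable to photo-Fries rearrangement under short-wavelength light. The electron-rich rings are also open to electrophiles. The synthesis is hard because each inter-ring ester derives from a 2,6-disubstituted benzoic acid, which acylates phenols poorly, and because ring B needs B2–O and B4–O told apart while B1 already carries an ester to a phenol. The strategy rests on ring B: a resorcinol with B2–OH and B4–O meta to each other, B3 and B5 unsubstituted, and B1 (ester) flanked by B2 and B6 (methyl). That is the pattern obtained when an ester- and methyl-substituted vinylketene (B1, B6, B5, B2) takes up a terminal ynol ether (B3, B4), the ketene carbonyl becoming B2–OH and the ynol ether oxygen the separately masked B4–O.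

## Retrosynthetic reasoning

Target 30 is traced to its A2 benzyl ether 29, and 29 is cut at the acyl C–O bond between the ring A carbonyl and B4–O, giving acid 27 (used as its chloride 28) and the didepside diol 24. This bond is cut first because ring A is the simplest unit, reachable from 1 in three steps, and because B4–OH is the only unchelated phenol of 24. The forward acylation therefore needs no protection of B2–OH. The A2 oxygen is masked as a benzyl ether to stop self-acylation, and this ether comes off last under neutral conditions that leave both ester bonds alone.

Diol 24 is traced to its B4 tert-butyl ether 23. This is only a change of protecting group, but it matters: 23 is what the ring construction delivers, with B2–O free and B4–O masked, so the two ring B oxygens never have to be distinguished by a selective reaction.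

Ether 23 is disconnected across ring B at four bonds, B1–B2, B2–B3, B4–B5 and B5–B6, giving diazo ketone 11 and ynol ether 18. The cut is made here because it removes the hardest bond of the molecule from the list of bonds to be made on an aromatic acid: the hindered B1 ester is carried through the ring formation as an ordinary enoate ester. The forward reaction has to turn 11 into a vinylketene, add 18 in the right orientation and close the six-membered ring. The ketene carbonyl ends as B2–OH and the alkyne oxygen as B4–O.

Ynol ether 18 is traced through dichlorovinyl ether 15 to 12 and 13. A tert-butyl group is chosen for the alkyne oxygen because 18 is distillable and is known to add to ketenes in the required sense, and because its aryl ether is cleaved by acid. A parent silyl ynol ether would play the same role but has no dependable preparation.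

Diazo ketone 11 is traced to methyl ketone 9 through its trifluoroacetyl derivative 10, by cutting the C=N bond (diazo transfer). The other way to such compounds, acylation of a diazoalkane by the acid chloride of the same chain, is set aside. A diazoalkane adds as a 1,3-dipole to a doubly activated, fumarate-like alkene faster than is acceptable, whereas diazo transfer to an activated methyl ketone leaves the alkene alone.

Ketone 9 is cut at its ester C–O bond into acid 8 and phenol 4. Both partners are unhindered here, an acrylic-type acid and a phenol flanked by two CH positions, so this is where the ring B to ring C ester is actually formed.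

Acid 8 is traced through its tert-butyl ester 7 to diketone 5 and ylide 6 by cutting the C2=C3 double bond. The diketone is symmetrical, so there is no regiochemical question, and a stabilised ylide should give the E alkene that the later ring closure needs.

Phenol 4 (via 3 and 2) and acid 27 (via 26 and 25) both go back to 1. Each sequence uses the same fact in opposite directions: the unchelated 4-hydroxyl of 1 is alkylated first, and the chelated 2-hydroxyl only under more forcing conditions.

## Alternatives that were turned down

Alternative 1: Ring A of the dibenzyl ether A1 of the target is cut at A3–A4 and A5–A6. This gives the 2-pyranone-5-carboxylate A2, already esterified to the benzyl-protected B–C didepside, and the ketene acetal A3. The forward key step is an inverse-electron-demand [4+2] cycloaddition of A3 across C3 and C6 of the pyranone, followed by loss of the lactone bridge and of one methoxy group as its alcohol to aromatise ring A. Hydrogenolysis of A1 would finish the synthesis.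
- For: the orientation follows the known coumalate pattern, the A4 methoxy group arrives in place, and the ring is formed late and thermally, without light or a diazo compound. On convergence it is stronger than the chosen route.
- Against: A2 carries a 4-benzyloxy donor and a 6-methyl group. Both lower its reactivity as an electron-poor diene and hinder the terminus that A3 must attack, so forcing conditions would be needed, under which the nucleophilic A3 can also attack the two aryl ester bonds. A2 also presupposes the B–C didepside, whose hindered B1 ester would have to be made by classical acylation, as would the ester of the 4,6-disubstituted pyranone acid.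
- Comparison: it builds the ring whose ester bond is the easier one and leaves ring B as an unsolved problem. The chosen route is linear, but it delivers ring B with its hindered ester and its oxygen differentiation already in place.

Alternative 2: Ring C is cut at C1–C2 and C5–C6 into the 1,1-dimethoxy-3-silyloxy diene A5 and the alkynoate A6. The forward key step is a [4+2] cycloaddition with loss of one methoxy group as its alcohol, giving the silyl ether A4; desilylation of A4 gives phenol 4.
- For: the regiochemistry is fixed by the matched polarisation of both partners, and the C2–OMe / C4–O difference is built in. The step is more dependable than a photochemical cascade, so on reliability of the key step this alternative is stronger.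
- Against: ring C is the least demanding part of the molecule. Phenol 4 is reached from commercial 1 in three routine steps, whereas A5 is moisture-sensitive and must be prepared, and A6, with a methyl group on its β-carbon, is a sluggish dienophile. No steps are saved, and none of the inter-ring ester bonds is addressed.
- Comparison: both hindered esters and the differentiation of ring B would remain for classical methods. The chosen route spends its ring construction on ring B, where classical chemistry is weakest, and takes ring C from 1.

Alternative 3: Ring A is cut at A1–A6, leading back to the aryl 3,5,7-trioxooctanoate A8, in which the polyketide chain is an ester of B4–O of the B–C didepside. The forward key step is a base-mediated aldol condensation of C2 onto the C7 ketone, then dehydration and enolisation, giving the 4-O-demethyl compound A7. A7 would then need selective methylation of A4–OH.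
- For: it is biomimetic, needs no protecting group on ring A, and forms the A–B ester from an unhindered acid, which is the same logic the chosen route applies to ring B. Methylating the only unchelated phenol of A7 is plausible. On protecting-group economy it is stronger.
- Against: A8 is an aryl ester, hence an activated ester, of a triketo acid. Under base its enolates can expel the ring B phenoxide by Claisen-type C-acylation or by lactonisation to a hydroxypyranone, and these modes compete with the aldol mode. The base also threatens the B–C ester, and assembling A8 on a base-sensitive didepside is itself difficult. The hindered B1 ester would still have to be made classically.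
- Comparison: it solves the easier of the two ester problems, which the chosen route handles simply with acid chloride 28, and leaves the harder one.

Key step: step 10

## Route

Remark on the chemistry: compounds 1, 5, 6, 12 and 13 are taken to be commercial, and the oxygen of the alkyne partner is carried as a tert-butyl ether for the reasons given above. In the steps, "ring C aryl" means the 3-methoxy-4-(methoxycarbonyl)-5-methylphenyl group of phenol 4.

Step 1
Reactants: 1 methyl orsellinate (methyl 2,4-dihydroxy-6-methylbenzoate)
Product: 2 methyl 4-(benzyloxy)-2-hydroxy-6-methylbenzoate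
Conditions: BnBr (1.05 equiv), K2CO3, acetone, reflux
Reagents that add atoms: benzyl bromide, BrCc1ccccc1
Why: Williamson etherification; the 4-hydroxyl is para to the ester, not hydrogen-bonded and more acidic than the chelated 2-hydroxyl, so one equivalent of halide should alkylate it selectively.

Step 2
Reactants: 2 methyl 4-(benzyloxy)-2-hydroxy-6-methylbenzoate
Product: 3 methyl 4-(benzyloxy)-2-methoxy-6-methylbenzoate
Conditions: MeI (3 equiv), K2CO3, DMF, 50 °C
Reagents that add atoms: iodomethane, CI
Why: Williamson O-methylation of the remaining chelated phenol, which needs the polar aprotic solvent and excess halide; the methyl ester and benzyl ether are inert.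

Step 3
Reactants: 3 methyl 4-(benzyloxy)-2-methoxy-6-methylbenzoate
Product: 4 methyl 4-hydroxy-2-methoxy-6-methylbenzoate
Conditions: H2 (1 atm), 10% Pd/C, EtOAc/MeOH, rt
Reagents that add atoms: none
Why: Hydrogenolysis of the benzyl aryl ether; the methyl ester and methyl ether are untouched, and the freed hydroxyl is the one that will carry ring B.

Step 4
Reactants: 5 butane-2,3-dione (3 equiv); 6 tert-butyl (triphenyl-λ5-phosphanylidene)acetate
Product: 7 tert-butyl (E)-3-methyl-4-oxopent-2-enoate
Conditions: CH2Cl2, 0 °C to rt
Reagents that add atoms: none
Why: Wittig olefination of an activated 1,2-diketone carbonyl by a stabilised ylide; the excess of the symmetrical diketone suppresses double olefination, and the stabilised ylide should place the ester trans to the larger acetyl group (E).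

Step 5
Reactants: 7 tert-butyl (E)-3-methyl-4-oxopent-2-enoate
Product: 8 (E)-3-methyl-4-oxopent-2-enoic acid
Conditions: CF3CO2H/CH2Cl2 (1:3), 0 °C to rt; evaporate with toluene
Reagents that add atoms: none
Why: Acidolysis of the tert-butyl ester by loss of the tert-butyl cation as the alkene; the E acid cannot close to a lactol, so the geometry should survive short exposure to cold acid.

Step 6
Reactants: 8 (E)-3-methyl-4-oxopent-2-enoic acid (1.2 equiv); 4 methyl 4-hydroxy-2-methoxy-6-methylbenzoate
Product: 9 ring C aryl (E)-3-methyl-4-oxopent-2-enoate
Conditions: EDC·HCl, DMAP (cat.), CH2Cl2, 0 °C to rt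
Reagents that add atoms: none
Why: Steglich-type carbodiimide esterification; the acid is unhindered and the phenol is flanked by two CH positions, so the ester that becomes the hindered B1 ester should form without difficulty at this stage.

Step 7
Reactants: 9 ring C aryl (E)-3-methyl-4-oxopent-2-enoate
Product: 11 ring C aryl (E)-5-diazo-3-methyl-4-oxopent-2-enoate, via trifluoroacetyl diketone 10 (not isolated)
Conditions: LiN(SiMe3)2 (1.1 equiv), THF, −78 °C, inverse addition; CF3CO2CH2CF3 (1.2 equiv), −78 °C; dilute HCl work-up; then MsN3 (1.5 equiv), Et3N (1.5 equiv), H2O (1 equiv), MeCN, rt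
Reagents that add atoms: methanesulfonyl azide, CS(=O)(=O)N=[N+]=[N-] (both diazo nitrogens of 11); 2,2,2-trifluoroethyl trifluoroacetate, O=C(OCC(F)(F)F)C(F)(F)F (the trifluoroacetyl group of 10 only)
Why: Detrifluoroacetylative diazo transfer (a Regitz-type transfer to an activated ketone): the only enolisable position of the ketone is its terminal methyl group, kinetic Claisen trifluoroacetylation gives 10, and the sulfonyl azide then transfers the diazo group with loss of the trifluoroacetyl group onto the sulfonamide nitrogen. This method is chosen because it leaves the electron-poor alkene alone, where acylation of a diazoalkane by the acid chloride would be accompanied by dipolar cycloaddition.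

Step 8
Reactants: 12 potassium tert-butoxide (1.1 equiv); 13 trichloroethylene
Product: 15 (E)-1,2-dichloro-1-tert-butoxyethene, via dichloroacetylene 14 (not isolated)
Conditions: THF, −50 °C to rt (14 is toxic and explosive and is only generated and consumed in solution)
Reagents that add atoms: none
Why: Base-mediated dehydrochlorination of 13 followed by anti addition of tert-butoxide and a proton across the chloroalkyne, the general route to 1,2-dichlorovinyl ethers; the geometry of 15 is of no consequence for the next step.

Step 9
Reactants: 15 (E)-1,2-dichloro-1-tert-butoxyethene
Product: 18 tert-butoxyacetylene, via 1-tert-butoxy-2-chloroacetylene 16 (not isolated), via lithium tert-butoxyacetylide 17 (not isolated)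
Conditions: n-BuLi (2.2 equiv), Et2O, −78 to −40 °C; MeOH, −78 °C; cold aqueous wash, distillation below 40 °C, storage at −20 °C
Reagents that add atoms: n-butyllithium, [Li]CCCC (the lithium of 17 only)
Why: Dehydrochlorination to the chloroalkynyl ether and chlorine–lithium exchange give the lithium alkoxyacetylide, the established route from dichlorovinyl ethers to ynol ethers; cold protonation gives the terminal ynol ether, which must be kept cold because it loses the alkene to give ketene on warming.

Step 10
Reactants: 11 ring C aryl (E)-5-diazo-3-methyl-4-oxopent-2-enoate; 18 tert-butoxyacetylene (3 equiv)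
Product: 23 ring C aryl 4-tert-butoxy-2-hydroxy-6-methylbenzoate, via vinylketene 19 (not isolated), via 4-vinylcyclobutenone 20 (not isolated), via dienylketene 21 (not isolated), via cyclohexa-2,4-dienone 22 (not isolated)
Conditions: hν (365 nm LEDs, Pyrex), ClCH2CH2Cl (0.05 M), argon, 15 °C; remove excess 18 under reduced pressure; then toluene, 80 °C
Reagents that add atoms: none
Why: Excitation of 11 should expel dinitrogen with 1,2-shift of the alkenyl carbon to the former diazo carbon (Wolff rearrangement, forming B5–B6) and give vinylketene 19 with its alkene geometry intact. The ketene C=C then adds ynol ether 18 in a regioselective [2+2] cycloaddition, the unsubstituted alkyne carbon bonding to the ketene carbonyl carbon (B2–B3) and the oxygen-bearing carbon to the ketene α-carbon (B4–B5), to give 4-vinylcyclobutenone 20. Reversible four-electron electrocyclic opening of 20, thermal or photochemical, gives dienylketene 21, and the isomer with the alkenyl arm turned toward the ketene closes ring B by a six-electron disrotatory electrocyclisation (B1–B2) to cyclohexadienone 22, which tautomerises to phenol 23. The closest known reaction type is the Danheiser benzannulation in its diazo ketone (photochemical Wolff) variant, established for alkenyl diazomethyl ketones with alkoxy- and silyloxyalkynes. No stereocentre is set; those of 20 and 22 are lost on aromatisation. The selectivity needed is the orientation of the [2+2] step, which must place the ether oxygen meta to the new hydroxyl; it is secured by the polarisation of the ynol ether, whose β-carbon is the nucleophile. The E geometry of the enoate holds the aryloxycarbonyl group away from the ketene, so that 19 is open to cycloaddition and not to oxa-6π closure onto the ester carbonyl, and places that group on the outside of the terminus in the final closure. Long-wavelength light is used because the aryl ester would be liable to photo-Fries cleavage at 254 nm, and excess 18 is removed before heating so that ketene from its decomposition cannot acetylate the new phenol.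

Step 11
Reactants: 23 ring C aryl 4-tert-butoxy-2-hydroxy-6-methylbenzoate
Product: 24 ring C aryl 2,4-dihydroxy-6-methylbenzoate
Conditions: CF3CO2H/CH2Cl2 (1:4), Et3SiH (2 equiv), 0 °C to rt
Reagents that add atoms: none
Why: Acidolysis of the aryl tert-butyl ether; the silane reduces the tert-butyl cation so that it cannot alkylate the electron-rich ring at B3 or B5, and the aryl and methyl esters are stable to anhydrous acid.

Step 12
Reactants: 1 methyl orsellinate
Product: 25 methyl 2-hydroxy-4-methoxy-6-methylbenzoate
Conditions: MeI (1.1 equiv), K2CO3, acetone, reflux
Reagents that add atoms: iodomethane, CI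
Why: Williamson methylation that should be selective for the unchelated, more acidic 4-hydroxyl, as in step 1.

Step 13
Reactants: 25 methyl 2-hydroxy-4-methoxy-6-methylbenzoate
Product: 26 methyl 2-(benzyloxy)-4-methoxy-6-methylbenzoate
Conditions: BnBr (1.5 equiv), K2CO3, DMF, 60 °C
Reagents that add atoms: benzyl bromide, BrCc1ccccc1
Why: Williamson benzylation of the chelated phenol under forcing conditions; the benzyl ether prevents self-acylation of ring A later and is removable without touching ester bonds.

Step 14
Reactants: 26 methyl 2-(benzyloxy)-4-methoxy-6-methylbenzoate
Product: 27 2-(benzyloxy)-4-methoxy-6-methylbenzoic acid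
Conditions: KOH, DMSO/H2O, 90 °C; then dilute HCl, 0 °C
Reagents that add atoms: potassium hydroxide, [K+].[OH-]
Why: Saponification of a 2,6-disubstituted benzoate, which needs poorly solvated hydroxide in aqueous DMSO; both ethers are inert, and with both ring oxygens etherified the acid should not decarboxylate on cold acidification.

Step 15
Reactants: 27 2-(benzyloxy)-4-methoxy-6-methylbenzoic acid (1.1 equiv); 24 ring C aryl 2,4-dihydroxy-6-methylbenzoate
Product: 29 ring C aryl 4-{[2-(benzyloxy)-4-methoxy-6-methylbenzoyl]oxy}-2-hydroxy-6-methylbenzoate, via acid chloride 28 (not isolated)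
Conditions: (COCl)2, DMF (cat.), CH2Cl2, 0 °C to rt; evaporate; then 24, Et3N (1.2 equiv), DMAP (cat.), CH2Cl2, 0 °C to rt
Reagents that add atoms: oxalyl chloride, O=C(Cl)C(=O)Cl (the chlorine of 28 only)
Why: Acid chloride formation with Vilsmeier-type catalysis, then DMAP-catalysed acylation of a phenol; B4–OH is unchelated, more acidic and unhindered, whereas B2–OH is locked in a hydrogen bond to the B1 ester carbonyl, so monoacylation at B4–O is expected. The existing B1 ester is a 2,6-disubstituted benzoate and should resist acyl transfer.

Step 16
Reactants: 29 ring C aryl 4-{[2-(benzyloxy)-4-methoxy-6-methylbenzoyl]oxy}-2-hydroxy-6-methylbenzoate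
Product: 30 the target, 3-methoxy-4-(methoxycarbonyl)-5-methylphenyl 2-hydroxy-4-[(2-hydroxy-4-methoxy-6-methylbenzoyl)oxy]-6-methylbenzoate
Conditions: H2 (1 atm), 10% Pd/C, EtOAc, rt
Reagents that add atoms: none
Why: Hydrogenolysis of the last benzyl ether under neutral conditions, which aryl esters, methyl ester and methyl ethers tolerate; it frees A2–OH and completes the target.

## Compound list

1 | methyl orsellinate (methyl 2,4-dihydroxy-6-methylbenzoate) | COC(=O)c1c(C)cc(O)cc1O | starting material
2 | methyl 4-(benzyloxy)-2-hydroxy-6-methylbenzoate | COC(=O)c1c(C)cc(OCc2ccccc2)cc1O | intermediate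
3 | methyl 4-(benzyloxy)-2-methoxy-6-methylbenzoate | COC(=O)c1c(C)cc(OCc2ccccc2)cc1OC | intermediate
4 | methyl 4-hydroxy-2-methoxy-6-methylbenzoate | COC(=O)c1c(C)cc(O)cc1OC | intermediate
5 | butane-2,3-dione | CC(=O)C(C)=O | starting material
6 | tert-butyl (triphenyl-λ5-phosphanylidene)acetate | CC(C)(C)OC(=O)C=P(c1ccccc1)(c1ccccc1)c1ccccc1 | starting material
7 | tert-butyl (E)-3-methyl-4-oxopent-2-enoate | CC(=O)/C(C)=C/C(=O)OC(C)(C)C | intermediate
8 | (E)-3-methyl-4-oxopent-2-enoic acid | CC(=O)/C(C)=C/C(=O)O | intermediate
9 | 3-methoxy-4-(methoxycarbonyl)-5-methylphenyl (E)-3-methyl-4-oxopent-2-enoate | CC(=O)/C(C)=C/C(=O)Oc1cc(C)c(C(=O)OC)c(OC)c1 | intermediate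
10 | 3-methoxy-4-(methoxycarbonyl)-5-methylphenyl (E)-7,7,7-trifluoro-3-methyl-4,6-dioxohept-2-enoate | O=C(CC(=O)/C(C)=C/C(=O)Oc1cc(C)c(C(=O)OC)c(OC)c1)C(F)(F)F | intermediate (not isolated)
11 | 3-methoxy-4-(methoxycarbonyl)-5-methylphenyl (E)-5-diazo-3-methyl-4-oxopent-2-enoate | [N-]=[N+]=CC(=O)/C(C)=C/C(=O)Oc1cc(C)c(C(=O)OC)c(OC)c1 | intermediate
12 | potassium tert-butoxide | CC(C)(C)[O-].[K+] | starting material
13 | trichloroethylene | ClC=C(Cl)Cl | starting material
14 | dichloroacetylene | ClC#CCl | intermediate (not isolated)
15 | (E)-1,2-dichloro-1-tert-butoxyethene | CC(C)(C)O/C(Cl)=C\Cl | intermediate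
16 | 1-tert-butoxy-2-chloroacetylene | CC(C)(C)OC#CCl | intermediate (not isolated)
17 | lithium tert-butoxyacetylide | [Li]C#COC(C)(C)C | intermediate (not isolated)
18 | tert-butoxyacetylene (2-(ethynyloxy)-2-methylpropane) | C#COC(C)(C)C | intermediate
19 | 3-methoxy-4-(methoxycarbonyl)-5-methylphenyl (2E)-3-methyl-5-oxopenta-2,4-dienoate | O=C=C/C(C)=C/C(=O)Oc1cc(C)c(C(=O)OC)c(OC)c1 | intermediate (not isolated)
20 | 3-methoxy-4-(methoxycarbonyl)-5-methylphenyl (E)-3-(2-tert-butoxy-4-oxocyclobut-2-en-1-yl)but-2-enoate, racemic | CC(C)(C)OC1=CC(=O)C1/C(C)=C/C(=O)Oc1cc(C)c(C(=O)OC)c(OC)c1 | intermediate (not isolated)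
21 | 3-methoxy-4-(methoxycarbonyl)-5-methylphenyl (2E,4E)-5-tert-butoxy-3-methyl-7-oxohepta-2,4,6-trienoate | O=C=C/C(OC(C)(C)C)=C\C(C)=C\C(=O)Oc1cc(C)c(C(=O)OC)c(OC)c1 | intermediate (not isolated)
22 | 3-methoxy-4-(methoxycarbonyl)-5-methylphenyl 4-tert-butoxy-2-methyl-6-oxocyclohexa-2,4-diene-1-carboxylate, racemic | O=C1C=C(OC(C)(C)C)C=C(C)C1C(=O)Oc1cc(C)c(C(=O)OC)c(OC)c1 | intermediate (not isolated)
23 | 3-methoxy-4-(methoxycarbonyl)-5-methylphenyl 4-tert-butoxy-2-hydroxy-6-methylbenzoate | COC(=O)c1c(C)cc(OC(=O)c2c(C)cc(OC(C)(C)C)cc2O)cc1OC | intermediate
24 | 3-methoxy-4-(methoxycarbonyl)-5-methylphenyl 2,4-dihydroxy-6-methylbenzoate | COC(=O)c1c(C)cc(OC(=O)c2c(C)cc(O)cc2O)cc1OC | intermediate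
25 | methyl 2-hydroxy-4-methoxy-6-methylbenzoate | COC(=O)c1c(C)cc(OC)cc1O | intermediate
26 | methyl 2-(benzyloxy)-4-methoxy-6-methylbenzoate | COC(=O)c1c(C)cc(OC)cc1OCc1ccccc1 | intermediate
27 | 2-(benzyloxy)-4-methoxy-6-methylbenzoic acid | OC(=O)c1c(C)cc(OC)cc1OCc1ccccc1 | intermediate
28 | 2-(benzyloxy)-4-methoxy-6-methylbenzoyl chloride | ClC(=O)c1c(C)cc(OC)cc1OCc1ccccc1 | intermediate (not isolated)
29 | 3-methoxy-4-(methoxycarbonyl)-5-methylphenyl 4-{[2-(benzyloxy)-4-methoxy-6-methylbenzoyl]oxy}-2-hydroxy-6-methylbenzoate | COC(=O)c1c(C)cc(OC(=O)c2c(C)cc(OC(=O)c3c(C)cc(OC)cc3OCc3ccccc3)cc2O)cc1OC | intermediate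
30 | 3-methoxy-4-(methoxycarbonyl)-5-methylphenyl 2-hydroxy-4-[(2-hydroxy-4-methoxy-6-methylbenzoyl)oxy]-6-methylbenzoate | COC(=O)c1c(C)cc(OC(=O)c2c(C)cc(OC(=O)c3c(C)cc(OC)cc3O)cc2O)cc1OC | target

## Step count and uncertain steps

Total step count: 16. Longest linear sequence: 9 steps (steps 1, 2, 3, 6, 7, 10, 11, 15, 16).

Step 10 (key step). The most likely failure is diversion of the ketenes before the ring closes. The possible processes are:
- capture of 19 or 21 by the hydroxyl of phenol already formed;
- photoisomerisation of the enoate double bond, followed by oxa-6π closure of the ketene onto the ester carbonyl;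
- photo-Fries cleavage of the aryl ester if the light is too energetic;
- stalling at the cyclobutenone stage;
- acetylation of the product by ketene released from warm 18.

The fallback gives up the ring construction and makes the hindered ester classically, through a mixed anhydride in acid medium. It sets out from 1 and 4 and comes back to the route at 24. Exhaustive benzylation of 1 (BnBr, K2CO3, DMF) would give methyl 2,4-bis(benzyloxy)-6-methylbenzoate F1, and saponification (KOH, aqueous DMSO) would give 2,4-bis(benzyloxy)-6-methylbenzoic acid F2. Activation with trifluoroacetic anhydride in toluene would form 2,4-bis(benzyloxy)-6-methylbenzoic trifluoroacetic anhydride F3, which would acylate phenol 4 in the same flask to give 3-methoxy-4-(methoxycarbonyl)-5-methylphenyl 2,4-bis(benzyloxy)-6-methylbenzoate F4. Hydrogenolysis (H2, Pd/C) would then give 24.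

Step 7. The lithium enolate of 9 is generated in a molecule that also holds an aryl ester and a doubly activated alkene. Self-condensation by Claisen acylation or Michael addition may therefore compete with trifluoroacetylation. The fallback avoids the lithium enolate. It sets out from 9 and comes back at 10. Soft enolisation (Me3SiOTf, Et3N, CH2Cl2, 0 °C) would give 3-methoxy-4-(methoxycarbonyl)-5-methylphenyl (2E)-3-methyl-4-(trimethylsilyloxy)penta-2,4-dienoate F5. C-Acylation of this silyl enol ether with trifluoroacetic anhydride and pyridine would give 10, which is then taken through the sulfonyl azide stage of step 7 to 11.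

Step 9. The ynol ether 18 is volatile and thermally labile. It may be lost on separation from the solvent, or may eliminate its alkene to give ketene during distillation. The fallback avoids the organolithium route and ethereal solvents. It replaces 15 by commercial tert-butyl vinyl ether F6 and comes back to the route at 18. Bromination at −78 °C would give 1,2-dibromo-1-tert-butoxyethane F7, and dehydrobromination with Et3N would give (Z)-1-bromo-2-tert-butoxyethene F8. Elimination with NaNH2 in liquid ammonia, from which 18 is isolated by extraction into pentane after quenching, would complete it.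

Step 15. Under basic conditions the hindered acid chloride may react sluggishly. That would leave room for acylation of B2–OH as well, or for phenoxide-mediated acyl transfer at the existing B1 ester. The fallback changes the activation from a base-mediated acyl chloride to an acid-mediated mixed anhydride. It sets out from 27 and 24 and comes back at 29. Acid 27 and trifluoroacetic anhydride in toluene would form 2-(benzyloxy)-4-methoxy-6-methylbenzoic trifluoroacetic anhydride F9, which would acylate the unchelated B4–OH of 24 without any phenoxide being present.

## Further compounds

F1 | step 10 | methyl 2,4-bis(benzyloxy)-6-methylbenzoate | COC(=O)c1c(C)cc(OCc2ccccc2)cc1OCc1ccccc1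
F2 | step 10 | 2,4-bis(benzyloxy)-6-methylbenzoic acid | OC(=O)c1c(C)cc(OCc2ccccc2)cc1OCc1ccccc1
F3 | step 10 | 2,4-bis(benzyloxy)-6-methylbenzoic trifluoroacetic anhydride | O=C(OC(=O)C(F)(F)F)c1c(C)cc(OCc2ccccc2)cc1OCc1ccccc1
F4 | step 10 | 3-methoxy-4-(methoxycarbonyl)-5-methylphenyl 2,4-bis(benzyloxy)-6-methylbenzoate | COC(=O)c1c(C)cc(OC(=O)c2c(C)cc(OCc3ccccc3)cc2OCc2ccccc2)cc1OC
F5 | step 7 | 3-methoxy-4-(methoxycarbonyl)-5-methylphenyl (2E)-3-methyl-4-(trimethylsilyloxy)penta-2,4-dienoate | C=C(O[Si](C)(C)C)/C(C)=C/C(=O)Oc1cc(C)c(C(=O)OC)c(OC)c1
F6 | step 9 | tert-butyl vinyl ether | C=COC(C)(C)C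
F7 | step 9 | 1,2-dibromo-1-tert-butoxyethane | BrCC(Br)OC(C)(C)C
F8 | step 9 | (Z)-1-bromo-2-tert-butoxyethene | Br/C=C\OC(C)(C)C
F9 | step 15 | 2-(benzyloxy)-4-methoxy-6-methylbenzoic trifluoroacetic anhydride | O=C(OC(=O)C(F)(F)F)c1c(C)cc(OC)cc1OCc1ccccc1
A1 | alternative 1 | 3-methoxy-4-(methoxycarbonyl)-5-methylphenyl 2-(benzyloxy)-4-{[2-(benzyloxy)-4-methoxy-6-methylbenzoyl]oxy}-6-methylbenzoate | COC(=O)c1c(C)cc(OC(=O)c2c(C)cc(OC(=O)c3c(C)cc(OC)cc3OCc3ccccc3)cc2OCc2ccccc2)cc1OC
A2 | alternative 1 | 3-(benzyloxy)-4-{[3-methoxy-4-(methoxycarbonyl)-5-methylphenoxy]carbonyl}-5-methylphenyl 4-(benzyloxy)-6-methyl-2-oxo-2H-pyran-5-carboxylate | COC(=O)c1c(C)cc(OC(=O)c2c(C)cc(OC(=O)c3c(C)oc(=O)cc3OCc3ccccc3)cc2OCc2ccccc2)cc1OC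
A3 | alternative 1 | 1,1-dimethoxyethene | C=C(OC)OC
A4 | alternative 2 | methyl 2-methoxy-6-methyl-4-(trimethylsilyloxy)benzoate | COC(=O)c1c(C)cc(O[Si](C)(C)C)cc1OC
A5 | alternative 2 | 1,1-dimethoxy-3-(trimethylsilyloxy)buta-1,3-diene | COC(OC)=CC(=C)O[Si](C)(C)C
A6 | alternative 2 | methyl but-2-ynoate | CC#CC(=O)OC
A7 | alternative 3 | 3-methoxy-4-(methoxycarbonyl)-5-methylphenyl 4-[(2,4-dihydroxy-6-methylbenzoyl)oxy]-2-hydroxy-6-methylbenzoate | Cc1cc(O)cc(O)c1C(=O)Oc1cc(C)c(C(=O)Oc2cc(C)c(C(=O)OC)c(OC)c2)c(O)c1
A8 | alternative 3 | 3-hydroxy-4-{[3-methoxy-4-(methoxycarbonyl)-5-methylphenoxy]carbonyl}-5-methylphenyl 3,5,7-trioxooctanoate | CC(=O)CC(=O)CC(=O)CC(=O)Oc1cc(C)c(C(=O)Oc2cc(C)c(C(=O)OC)c(OC)c2)c(O)c1
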